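## Structural features

The target is a germacranolide: a cyclodeca-1(10),4-diene whose two trisubstituted E-olefins (C1=C10 and C4=C5, each with a methyl group) are separated by C2–C3. It is fused across C6–C7 to a butenolide (C6–O–C12(=O)–C11=C7) that carries an acetoxymethyl group (C13) on C11. There are three stereocentres and no two are adjacent: C2 (R, acetate) lies between the ring olefins, while C6 (R, lactone oxygen) and C8 (S, methacrylate) flank the sp2 carbon C7. C6 is allylic to both C4=C5 and C7=C11, so its C–O bond ionises easily and H6 is the acidic γ-hydrogen of the butenolide. The C2 and C13 acetates are allylic, the methacrylate is a polymerisable Michael acceptor, and the E,E-1,5-diene is prone to Cope rearrangement and acid-induced transannular cyclisation. The real difficulty is the strained ten-membered ring with two E-trisubstituted olefins, three different acyloxy groups on allylic positions, and a C2 centre too remote from C6/C8 for mutual control. The key step uses the 1,5-relationship of C1=C10 and C4=C5 across C2–C3: a bond between C5 and C10 turns the macrocycle into a trans-fused eudesmane whose ring A is a cyclohexa-1,3-diene (C1=C2–C3=C4) and whose ring B holds C6, C7 and C8 on a rigid chair.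

## Logic of the disconnections

30 to 28 and 29: the C2–O acyl bond is cut first because the ring allylic acetate is the most labile group. The gain is a free carbinol whose configuration can still be corrected. The forward step must acylate without a base able to remove H6.

28 to 27: the C2–H bond is cut, so C2 becomes a carbonyl. This removes the one stereocentre that ring B cannot control and links C2 to enolate chemistry. The forward step must be a 1,2-selective, reagent-controlled reduction of a ten-membered enone.

27 to 26: the C3–H bond is exchanged for an O–Si bond, which writes the ketone as its enol ether (C2=C3). This gives the conjugated triene C10=C1–C2=C3–C4=C5 needed for the next cut. The forward step must protonate C3 only, in the cold.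

26 to 25 (key): the π bonds C1=C10 and C4=C5 are exchanged for the σ bond C5–C10. The medium ring becomes a trans-decalin, and C5 and C10 appear as stereocentres whose trans relationship encodes both E geometries. The forward step must be a photochemical conrotatory opening with excitation of the diene only, and the product must be intercepted before thermal reclosure.

25 to 23 and 24: the C8–O acyl bond is cut. The methacrylate is the group least compatible with bases, oxidants and metals, so it is placed last before irradiation. The acylation must tolerate the silyl dienol ether.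

23 to 21 and 22: the C13–O bond is cut, C7=C11 is moved to C11=C13, and the C8 oxygen is tied back to C7 as an epoxide. One addition then delivers the butenolide, the C13 acetate and the free 8-hydroxyl, and the acidic H6 of the butenolide does not yet exist when the enol ether is made. The forward step needs attack at C13 under near-neutral conditions.

21 to 18 and 19: the O–Si bond is cut to the ring A enone. The forward step needs kinetic deprotonation at C1 only.

18 to 17: the epoxide C–O bonds are cut. The C8 stereocentre is traced to face selectivity on the decalin (angular methyl group). The oxidant must choose C7=C8 among four olefins.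

17 to 14 to 13: the diene C7=C8/C11=C13 is exchanged for C7=C11 plus a C8–O bond (1,4-dehydration), then the C8–O bond is cut. The γ-methylene of a butenolide is the position that electrophilic allylic oxidation reaches. The oxidation must prefer it to the ring A enone.

13 to 12 to 11: C7=C11 is moved back to the exocyclic position, then the C2 carbonyl is removed. The exocyclic olefin is what selenoxide elimination delivers, and C2 is oxidised while no other electron-rich allylic methylene is present. The oxidation must occur at C2, not at C5 or C15.

11 to 9 to 6 and 7: C11=C13 is traced to a C11–Se bond and then to the lactone α-C–H. The only demand is a single acidic site, which 6 provides.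

6 to 3 to 2 to 1: C5–H and C3=C4 are traced to an allylic alcohol (C3–O, C4=C5), then to the enone, then to the dienone. 1 already holds the skeleton, C6, C7, C10 and the lactone. The forward sequence must deliver hydrogen to the α-face of C5.

## Other disconnections considered

Alternative 1: The cut is C5–C6 plus the lactone C12–O bond. In the forward step CrCl2 (divalent chromium) with catalytic NiCl2 converts the (E)-alkenyl iodide of open-chain precursor A1 into an alkenylchromium. This adds to the C6 aldehyde, and the C6 alkoxide acylates on the cis methyl ester to give A2.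
- In favour: it is convergent, both rings form in one operation, the olefin geometries are set beforehand and alkenylchromium species keep their configuration, and no chiral-pool skeleton is needed.
- Against: C6 would be created during macrocyclisation with only remote centres (C8, C2) and ring conformation to steer it. The tetrasubstituted olefin bearing both aldehyde and ester is very electrophilic and must be kept geometrically pure. The closure needs high dilution and a large excess of chromium salt. The C8 silyl ether must still be exchanged for the methacrylate on the labile macrocycle.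
- Comparison: the chosen plan inherits C6 from 1 and makes the ring by cleaving a bicycle, without the entropic cost of end-to-end closure. The alternative is the equal or the better in convergence, in freedom to vary fragments, and in needing no photochemical equipment. Its total step count is expected to be similar or higher, with a shorter longest linear sequence.

Alternative 2: The cut is C9–C10. In the forward step Ni(cod)2 (zerovalent nickel), PBu3 and BEt3 couple the terminal epoxide with the alkyne of A3, with hydrogen delivered to C1, to give A4.
- In favour: cis addition across the alkyne fixes the E geometry and regiochemistry of C1=C10. C8 comes from the epoxide with retention, the C6–C8 oxygens come from a carbohydrate, the metal is catalytic, and the C8 hydroxyl emerges free.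
- Against: A4 has no butenolide. C11–C13, the C7=C11 olefin, the lactone and the C13 acetate must all be built on the formed ten-membered diene, with several protecting-group changes. The C7 stereocentre is made only to be destroyed. Closing a ten-membered ring that already holds an E-olefin by this coupling is demanding.
- Comparison: the alternative is the better in stereochemical certainty at C6 and C8 (chiral pool against face selectivity of an epoxidation) and in using a catalytic ring closure. The chosen plan is clearly better in step economy after ring formation (three steps against roughly ten).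

Alternative 3: The cut is C7–C8. In the forward step CrCl2 with catalytic NiCl2 converts the C7 iodide of iodobutenolide A5 into an alkenylchromium that adds to the C8 aldehyde, closing the ring and creating C8 in A6.
- In favour: the butenolide and C6 are complete before closure, all olefins are preset, and A6 is one acylation from the target.
- Against: C8 is formed in the ring closure, controlled only by the remote C6 centre and macrocycle conformation. The β,γ-unsaturated aldehyde is prone to conjugation. H6 and two allylic acetates face Lewis-acidic chromium salts. Stoichiometric chromium at high dilution is needed.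
- Comparison: this is the better plan in endgame economy (one step after ring formation against three) and in convergence. The chosen plan is better in stereocontrol, because C8 is fixed on a rigid decalin before the ring is opened, and it does not need asymmetric construction of C2 and C6 in an open chain.

Key step: step 14

Remarks on the chemistry:
- Eudesmane/germacrane numbering is used throughout (C14 = methyl on C10, C15 = methyl on C4, C13 = CH2 on C11).
- In 26 the central olefin C2=C3 is cis with respect to the ring (C1 and C4 on the same side). Because the silyloxy oxygen outranks C1, its sequence-rule descriptor is 2E.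
- The silyl enol ether is installed (step 11) before the butenolide exists, because a 7(11)-butenolide has an acidic H6 that would compete with C1–H. The butenolide, the C13 acetate and the 8α-hydroxyl are then released together under near-neutral conditions (step 12).
- 26 is handled only as a cold solution.

Step 1
Reactants: 1 α-santonin
Product: 2 1,2-dihydro-α-santonin
Conditions: H2 (1 atm), RhCl(PPh3)3 (5 mol %), benzene–EtOH, rt
Reagents that add atoms: none
Why: Homogeneous hydrogenation with RhCl(PPh3)3 reduces the disubstituted C1=C2 of the cross-conjugated dienone and leaves the tetrasubstituted C4=C5 alone; no stereocentre is formed.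

Step 2
Reactants: 2 1,2-dihydro-α-santonin
Product: 3 3β-hydroxyeudesm-4-en-6α,12-olide
Conditions: NaBH4, CeCl3·7H2O, MeOH, −78 → −20 °C
Reagents that add atoms: none
Why: Luche reduction gives 1,2-reduction of the enone; hydride adds axially from the α-face, opposite the 10β-methyl group, which should give the pseudo-equatorial 3β-alcohol (3S); the lactone is inert at this temperature.

Step 3
Reactants: 3 3β-hydroxyeudesm-4-en-6α,12-olide
Product: 6 5αH-eudesm-3-en-6α,12-olide, via sulfonylhydrazine adduct 4 (not isolated), via allylic diazene 5 (not isolated)
Conditions: 2-O2NC6H4SO2NHNH2, PPh3, EtO2CN=NCO2Et, N-methylmorpholine, −30 °C → rt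
Reagents that add atoms: none
Why: Reductive 1,3-transposition of an allylic alcohol through a monoalkyl diazene (Myers transposition): Mitsunobu displacement with inversion puts nitrogen on the α-face of C3, loss of sulfinic acid gives the diazene, and its retro-ene loss of N2 delivers hydrogen suprafacially to the α-face of C5. This sets the trans ring fusion (H5α) and moves the olefin to C3=C4.

Step 4
Reactants: 6 5αH-eudesm-3-en-6α,12-olide; 7 benzeneselenenyl chloride
Product: 9 11β-(phenylselanyl)-5αH-eudesm-3-en-6α,12-olide, via lithium enolate 8 (not isolated)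
Conditions: LiN(iPr)2, THF, −78 °C; then PhSeCl (1.0 equiv), −78 → −40 °C
Reagents that add atoms: benzeneselenenyl chloride (7), Cl[Se]c1ccccc1
Why: With no ketone present the lactone α-hydrogen is the only acidic site; α-selenenylation of the lithium enolate should occur on the β-face, anti to H7, as usual for trans-fused α-methyl lactones (the C11 centre is removed in step 5).

Step 5
Reactants: 9 11β-(phenylselanyl)-5αH-eudesm-3-en-6α,12-olide
Product: 11 5αH-eudesma-3,11(13)-dien-6α,12-olide (α-cyclocostunolide), via selenoxide 10 (not isolated)
Conditions: NaIO4, NaHCO3, MeOH–THF–H2O, 0 °C → rt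
Reagents that add atoms: none
Why: Periodate oxidises selenium without touching the ring olefin and the selenoxide undergoes syn elimination at room temperature; with selenium anti to H7 only the methyl hydrogens are available, so the exocyclic α-methylene lactone should result.

Step 6
Reactants: 11 5αH-eudesma-3,11(13)-dien-6α,12-olide
Product: 12 2-oxo-5αH-eudesma-3,11(13)-dien-6α,12-olide
Conditions: CrO3, 3,5-dimethylpyrazole, CH2Cl2, −20 °C
Reagents that add atoms: chromium trioxide, O=[Cr](=O)=O
Why: Allylic oxidation of a trisubstituted cyclohexene at the ring methylene next to the vinylic CH (the valencene-to-nootkatone pattern) gives the 3-en-2-one; the hexavalent chromium–pyrazole complex attacks the electron-rich ring olefin and not the electron-poor methylene lactone, and C5–H is tertiary, hindered and deactivated by the C6 oxygen.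

Step 7
Reactants: 12 2-oxo-5αH-eudesma-3,11(13)-dien-6α,12-olide
Product: 13 2-oxo-5αH-eudesma-3,7(11)-dien-6α,12-olide
Conditions: RhCl3·3H2O (10 mol %), EtOH, 70 °C
Reagents that add atoms: none
Why: Rhodium hydride addition–elimination moves the exocyclic olefin into the tetrasubstituted conjugated 7(11)-position, the thermodynamically preferred isomer; H7 is the only hydrogen that can be eliminated, so the isomerisation is regiospecific.

Step 8
Reactants: 13 2-oxo-5αH-eudesma-3,7(11)-dien-6α,12-olide
Product: 14 8β-hydroxy-2-oxo-5αH-eudesma-3,7(11)-dien-6α,12-olide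
Conditions: SeO2 (1.2 equiv), 1,4-dioxane, 90 °C
Reagents that add atoms: selenium dioxide, O=[Se]=O
Why: Riley-type allylic hydroxylation (ene reaction with selenium bonding to the α-carbon C11, then [2,3] shift) should attack the γ-methylene C8 of the more nucleophilic tetrasubstituted butenolide olefin in preference to the γ-methyl of the ring A enone, the oxygen-bearing C6–H and the neopentyl C1 methylene. Abstraction of the axial H8β is expected to give the 8β-alcohol, but the C8 configuration is erased in step 9 and does not matter.

Step 9
Reactants: 14 8β-hydroxy-2-oxo-5αH-eudesma-3,7(11)-dien-6α,12-olide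
Product: 17 2-oxo-5αH-eudesma-3,7,11(13)-trien-6α,12-olide, via sulfenate ester 15 (not isolated), via allylic sulfoxide 16 (not isolated)
Conditions: 2,4-(O2N)2C6H3SCl, pyridine, ClCH2CH2Cl, 0 → 60 °C
Reagents that add atoms: none
Why: 1,4-Dehydration of an allylic alcohol: the arenesulfenate undergoes [2,3] sigmatropic shift to the α-sulfinyl lactone, whose syn elimination can use only the C13 methyl hydrogens and so unveils the s-cis 7,11(13)-diene; the irreversible elimination drains the sulfenate–sulfoxide equilibrium.

Step 10
Reactants: 17 2-oxo-5αH-eudesma-3,7,11(13)-trien-6α,12-olide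
Product: 18 7α,8α-epoxy-2-oxo-5αH-eudesma-3,11(13)-dien-6α,12-olide
Conditions: mCPBA, NaHCO3, CH2Cl2, 0 °C
Reagents that add atoms: 3-chloroperoxybenzoic acid, OOC(=O)c1cccc(Cl)c1
Why: Prilezhaev epoxidation picks the only olefin that is not conjugated to a carbonyl group (trisubstituted C7=C8) and should approach from the α-face, anti to the homoallylic axial 10β-methyl group; this sets the C8–O configuration (8α) of the target.

Step 11
Reactants: 18 7α,8α-epoxy-2-oxo-5αH-eudesma-3,11(13)-dien-6α,12-olide; 19 tert-butyldimethylsilyl chloride
Product: 21 2-(tert-butyldimethylsilyloxy)-7α,8α-epoxy-5αH-eudesma-1,3,11(13)-trien-6α,12-olide, via potassium dienolate 20 (not isolated)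
Conditions: KN(SiMe3)2 (1.1 equiv), TBSCl (1.3 equiv, present from the start), THF, −78 → −40 °C
Reagents that add atoms: tert-butyldimethylsilyl chloride (19), CC(C)(C)[Si](C)(C)Cl
Why: Kinetic deprotonation of the enone at the α′ methylene C1 (axial H1α on the open α-face) with in situ O-silylation gives the cross-conjugated 2-silyloxy-1,3-diene without equilibration to the extended dienolate; at this stage the lactone is an α-methylene lactone with a fully substituted C7 and has no acidic hydrogen, which is why the enol ether is made before the butenolide.

Step 12
Reactants: 21 2-(tert-butyldimethylsilyloxy)-7α,8α-epoxy-5αH-eudesma-1,3,11(13)-trien-6α,12-olide; 22 acetic acid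
Product: 23 13-acetoxy-2-(tert-butyldimethylsilyloxy)-8α-hydroxy-5αH-eudesma-1,3,7(11)-trien-6α,12-olide
Conditions: Pd(PPh3)4 (5 mol %), AcOH (1.5 equiv), THF, 0 °C
Reagents that add atoms: acetic acid (22), CC(=O)O
Why: Tsuji–Trost 1,4-addition of a carboxylic acid to a vinyl epoxide: zerovalent palladium ionises the allylic C7–O bond, acetate attacks the unhindered primary terminus C13, and the olefin ends as the tetrasubstituted butenolide C7=C11. The C8–O bond is not touched, so the 8α-alcohol is revealed with retention, and the near-neutral medium should spare the silyl dienol ether.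

Step 13
Reactants: 23 13-acetoxy-2-(tert-butyldimethylsilyloxy)-8α-hydroxy-5αH-eudesma-1,3,7(11)-trien-6α,12-olide; 24 methacrylic anhydride
Product: 25 13-acetoxy-2-(tert-butyldimethylsilyloxy)-8α-(methacryloyloxy)-5αH-eudesma-1,3,7(11)-trien-6α,12-olide
Conditions: methacrylic anhydride, 4-(dimethylamino)pyridine (cat.), pyridine, CH2Cl2, 0 °C
Reagents that add atoms: methacrylic anhydride (24), C=C(C)C(=O)OC(=O)C(C)=C
Why: Nucleophile-catalysed acylation of the secondary allylic alcohol; the primary C13 oxygen is already acetylated and the silyl dienol ether tolerates the weakly basic medium.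

Step 14
Reactants: 25 13-acetoxy-2-(tert-butyldimethylsilyloxy)-8α-(methacryloyloxy)-5αH-eudesma-1,3,7(11)-trien-6α,12-olide
Product: 26 (6R,8S)-13-acetoxy-2-(tert-butyldimethylsilyloxy)-8-(methacryloyloxy)germacra-1(10),2,4,7(11)-tetraen-6,12-olide
Conditions: hν (254 nm, low-pressure Hg lamp, quartz), degassed THF, high dilution, −78 °C; solution used at once
Reagents that add atoms: none
Why: Light near 254 nm should be absorbed almost entirely by the homoannular silyloxydiene, which by the Woodward increments absorbs well to the red of the two enoate chromophores; from its excited singlet state the C5–C10 σ bond and the diene reorganise in a conrotatory 6π electrocyclic opening that creates the C1=C10 and C4=C5 π bonds and leaves the remaining double bond at C2=C3. The closest known reactions are the provitamin D to previtamin D opening and the opening of trans-fused bicyclic cyclohexa-1,3-dienes to E,Z,E-cyclodecatrienes. The ten-membered ring is not closed end to end: it arises by cleaving the bond shared by ring A and ring B, a ring expansion with no entropic penalty. No stereocentre is created; C5 and C10 are lost, and conrotation in the sense set by the helical twist of the trans-fused diene turns C6 and C9 outward and H5 and the C10 methyl inward, which gives E geometry at both new olefins and a cis ring junction at C2=C3. C6 and C8 are untouched. The step needs chemoselective excitation (secured by the diene being the strongest absorber at this wavelength) and suppression of thermal disrotatory reclosure and hydrogen shifts (secured by −78 °C and by desilylation in the cold in step 15).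

Step 15
Reactants: 26 (6R,8S)-13-acetoxy-2-(tert-butyldimethylsilyloxy)-8-(methacryloyloxy)germacra-1(10),2,4,7(11)-tetraen-6,12-olide
Product: 27 (6R,8S)-13-acetoxy-8-(methacryloyloxy)-2-oxogermacra-1(10)E,4E,7(11)-trien-6,12-olide
Conditions: Bu4NF, AcOH (1:1.5), THF, −78 → −40 °C, added to the cold solution from step 14
Reagents that add atoms: none
Why: Fluoride cleaves the O–Si bond and the buffered medium protonates the dienolate kinetically at its α-carbon C3, giving the β,γ-unsaturated ketone with C4=C5 intact; low temperature and acetic acid suppress base-induced conjugation and ester cleavage, and once the triene is interrupted thermal reclosure is no longer possible.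

Step 16
Reactants: 27 (6R,8S)-13-acetoxy-8-(methacryloyloxy)-2-oxogermacra-1(10)E,4E,7(11)-trien-6,12-olide
Product: 28 (2R,6R,8S)-13-acetoxy-2-hydroxy-8-(methacryloyloxy)germacra-1(10)E,4E,7(11)-trien-6,12-olide
Conditions: (S)-1-methyl-3,3-diphenyltetrahydro-1H,3H-pyrrolo[1,2-c][1,3,2]oxazaborole (0.5 equiv), catecholborane, toluene–CH2Cl2, −78 °C
Reagents that add atoms: none
Why: Corey–Bakshi–Shibata reduction; the trisubstituted alkenyl side (C1=C10) acts as the large group and the C3 methylene as the small one, so the (S)-oxazaborolidine should deliver hydride to the face that gives the (2R)-allylic alcohol; catecholborane at low temperature reduces 1,2 and should leave the butenolide, the methacrylate and the acetate alone.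

Step 17
Reactants: 28 (2R,6R,8S)-13-acetoxy-2-hydroxy-8-(methacryloyloxy)germacra-1(10)E,4E,7(11)-trien-6,12-olide; 29 acetic anhydride
Product: 30 (2R,6R,8S)-2,13-diacetoxy-8-(methacryloyloxy)germacra-1(10)E,4E,7(11)-trien-6,12-olide (target)
Conditions: Ac2O, pyridine, 4-(dimethylamino)pyridine (cat.), CH2Cl2, 0 °C
Reagents that add atoms: acetic anhydride (29), CC(=O)OC(C)=O
Why: Standard acylation of a secondary allylic alcohol under mild base; no stereocentre is touched and the product is the target.

Compound list

1 | α-santonin, (11S)-3-oxoeudesma-1,4-dien-6α,12-olide | C[C@H]1[C@@H]2CC[C@]3(C=CC(=O)C(=C3[C@H]2OC1=O)C)C | starting material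
2 | 1,2-dihydro-α-santonin, (11S)-3-oxoeudesm-4-en-6α,12-olide | C[C@H]1[C@@H]2CC[C@]3(CCC(=O)C(=C3[C@H]2OC1=O)C)C | intermediate
3 | (3S,11S)-3β-hydroxyeudesm-4-en-6α,12-olide | C[C@H]1[C@@H]2CC[C@]3(CC[C@H](O)C(=C3[C@H]2OC1=O)C)C | intermediate
4 | (11S)-3α-[1-(2-nitrobenzenesulfonyl)hydrazin-1-yl]eudesm-4-en-6α,12-olide | C[C@H]1[C@@H]2CC[C@]3(CC[C@@H](N(N)S(=O)(=O)c4ccccc4[N+](=O)[O-])C(=C3[C@H]2OC1=O)C)C | intermediate (not isolated)
5 | (11S)-3α-diazenyleudesm-4-en-6α,12-olide | C[C@H]1[C@@H]2CC[C@]3(CC[C@@H](N=N)C(=C3[C@H]2OC1=O)C)C | intermediate (not isolated)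
6 | (11S)-5αH-eudesm-3-en-6α,12-olide (trans-fused decalin; H7α; 13-methyl α) | C[C@H]1[C@@H]2CC[C@@]3(C)CCC=C(C)[C@@H]3[C@H]2OC1=O | intermediate
7 | benzeneselenenyl chloride | Cl[Se]c1ccccc1 | starting material
8 | lithium lactone enolate of 6 (C11=C12–OLi) | CC=1[C@@H]2CC[C@@]3(C)CCC=C(C)[C@@H]3[C@H]2OC=1[O-].[Li+] | intermediate (not isolated)
9 | 11β-(phenylselanyl)-5αH-eudesm-3-en-6α,12-olide (13-methyl α) | C[C@@]1([Se]c4ccccc4)[C@@H]2CC[C@@]3(C)CCC=C(C)[C@@H]3[C@H]2OC1=O | intermediate
10 | selenoxide of 9 (mixture at selenium) | C[C@@]1([Se](=O)c4ccccc4)[C@@H]2CC[C@@]3(C)CCC=C(C)[C@@H]3[C@H]2OC1=O | intermediate (not isolated)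
11 | 5αH-eudesma-3,11(13)-dien-6α,12-olide (α-cyclocostunolide) | C=C1[C@@H]2CC[C@@]3(C)CCC=C(C)[C@@H]3[C@H]2OC1=O | intermediate
12 | 2-oxo-5αH-eudesma-3,11(13)-dien-6α,12-olide | C=C1[C@@H]2CC[C@@]3(C)CC(=O)C=C(C)[C@@H]3[C@H]2OC1=O | intermediate
13 | 2-oxo-5αH-eudesma-3,7(11)-dien-6α,12-olide | CC1=C2CC[C@@]3(C)CC(=O)C=C(C)[C@@H]3[C@H]2OC1=O | intermediate
14 | 8β-hydroxy-2-oxo-5αH-eudesma-3,7(11)-dien-6α,12-olide | CC1=C2[C@H](O)C[C@@]3(C)CC(=O)C=C(C)[C@@H]3[C@H]2OC1=O | intermediate
15 | 8β-O-(2,4-dinitrobenzenesulfenyl) ester of 14 | CC1=C2[C@H](OSc4ccc(cc4[N+](=O)[O-])[N+](=O)[O-])C[C@@]3(C)CC(=O)C=C(C)[C@@H]3[C@H]2OC1=O | intermediate (not isolated)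
16 | 11β-(2,4-dinitrobenzenesulfinyl)-2-oxo-5αH-eudesma-3,7-dien-6α,12-olide (mixture at sulfur) | C[C@@]1(S(=O)c4ccc(cc4[N+](=O)[O-])[N+](=O)[O-])C2=CC[C@@]3(C)CC(=O)C=C(C)[C@@H]3[C@H]2OC1=O | intermediate (not isolated)
17 | 2-oxo-5αH-eudesma-3,7,11(13)-trien-6α,12-olide | C=C1C2=CC[C@@]3(C)CC(=O)C=C(C)[C@@H]3[C@H]2OC1=O | intermediate
18 | 7α,8α-epoxy-2-oxo-5αH-eudesma-3,11(13)-dien-6α,12-olide | C=C1[C@@]24O[C@H]4C[C@@]3(C)CC(=O)C=C(C)[C@@H]3[C@H]2OC1=O | intermediate
19 | tert-butyldimethylsilyl chloride | CC(C)(C)[Si](C)(C)Cl | starting material
20 | potassium 1,3-dien-2-olate of 18 | C=C1[C@@]24O[C@H]4C[C@@]3(C)C=C([O-])C=C(C)[C@@H]3[C@H]2OC1=O.[K+] | intermediate (not isolated)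
21 | 2-(tert-butyldimethylsilyloxy)-7α,8α-epoxy-5αH-eudesma-1,3,11(13)-trien-6α,12-olide | C=C1[C@@]24O[C@H]4C[C@@]3(C)C=C(O[Si](C)(C)C(C)(C)C)C=C(C)[C@@H]3[C@H]2OC1=O | intermediate
22 | acetic acid | CC(=O)O | starting material
23 | 13-acetoxy-2-(tert-butyldimethylsilyloxy)-8α-hydroxy-5αH-eudesma-1,3,7(11)-trien-6α,12-olide | O[C@H]1C[C@@]3(C)C=C(O[Si](C)(C)C(C)(C)C)C=C(C)[C@@H]3[C@H]2OC(=O)C(COC(C)=O)=C12 | intermediate
24 | methacrylic anhydride | C=C(C)C(=O)OC(=O)C(C)=C | starting material
25 | 13-acetoxy-2-(tert-butyldimethylsilyloxy)-8α-(methacryloyloxy)-5αH-eudesma-1,3,7(11)-trien-6α,12-olide (trans-fused; CH3-10β) | C=C(C)C(=O)O[C@H]1C[C@@]3(C)C=C(O[Si](C)(C)C(C)(C)C)C=C(C)[C@@H]3[C@H]2OC(=O)C(COC(C)=O)=C12 | intermediate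
26 | (6R,8S)-13-acetoxy-2-(tert-butyldimethylsilyloxy)-8-(methacryloyloxy)germacra-1(10),2,4,7(11)-tetraen-6,12-olide; 1(10)E, 4E, C2=C3 cis in the ring (2E by the sequence rules) | C=C(C)C(=O)O[C@H]1C/C(C)=C/C(O[Si](C)(C)C(C)(C)C)=C\C(C)=C\[C@H]2OC(=O)C(COC(C)=O)=C12 | intermediate
27 | (6R,8S)-13-acetoxy-8-(methacryloyloxy)-2-oxogermacra-1(10)E,4E,7(11)-trien-6,12-olide | C=C(C)C(=O)O[C@H]1C/C(C)=C/C(=O)C/C(C)=C/[C@H]2OC(=O)C(COC(C)=O)=C12 | intermediate
28 | (2R,6R,8S)-13-acetoxy-2-hydroxy-8-(methacryloyloxy)germacra-1(10)E,4E,7(11)-trien-6,12-olide | C=C(C)C(=O)O[C@H]1C/C(C)=C/[C@H](O)C/C(C)=C/[C@H]2OC(=O)C(COC(C)=O)=C12 | intermediate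
29 | acetic anhydride | CC(=O)OC(C)=O | starting material
30 | CNP0309304.1, (2R,6R,8S)-2,13-diacetoxy-8-(methacryloyloxy)germacra-1(10)E,4E,7(11)-trien-6,12-olide | C=C(C)C(=O)O[C@H]1C/C(C)=C/[C@H](OC(C)=O)C/C(C)=C/[C@H]2OC(=O)C(COC(C)=O)=C12 | target

Total step count: 17. Longest linear sequence: 17 steps from 1.

Least certain steps

Step 14 (key step). The most likely failure is incomplete conversion, because the ring-opened triene absorbs the same light and is returned to bicyclic dienes or isomerised further. The butenolide may also be excited and add across the neighbouring methacrylate double bond in a [2+2] photocycloaddition. Thermal disrotatory reclosure sets in if the solution warms before desilylation. The fallback removes the second olefinic ester from the irradiated molecule. It sets out from 23, which is irradiated under the same cold conditions to give the hydroxy triene silyl enol ether F1. Buffered fluoride in the cold then gives the 8-hydroxy ketone F2. F2 is esterified with 24 (4-(dimethylamino)pyridine, pyridine, CH2Cl2, −20 °C), which rejoins the route at 27.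

Step 8. The likely failure is loss of site selectivity: ene attack on the ring A enone at its γ-methyl group, α′-oxidation at C1, or over-oxidation of the new carbinol to the ketone. All arise because SeO2 distinguishes the two conjugated olefins only by their nucleophilicity. The fallback replaces the selenium ene reaction by a singlet-oxygen ene reaction, to which the ring A enone (no α-alkyl group) is inert. It sets out from 13. Photooxygenation (O2, 5,10,15,20-tetraphenylporphyrin, visible light, CH2Cl2, 0 °C) should abstract hydrogen from the methyl group geminal to the carbonyl and give the 7α-hydroperoxide F3. PPh3 reduces F3 to the 7α-hydroxy α-methylene lactone F4. Methyl N-(triethylammoniosulfonyl)carbamate (Burgess reagent, benzene, 50 °C) converts F4 through the sulfamate salt F5 by syn elimination towards C8 (H6 is anti to the C7–O bond and cannot take part). This rejoins the route at 17.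

Step 11. The likely failure is conjugate addition of the amide base or of the dienolate to the α-methylene lactone. The other danger is loss of kinetic control, with deprotonation at C5 and vinylogous β-elimination of the lactone oxygen. The fallback reverses the order, so that no α-methylene lactone is present when the base is used. It sets out from 18. Palladium-catalysed addition of 22 (as in step 12) gives the hydroxy acetate F6, and acylation with 24 gives the enone methacrylate F7. F7 is deprotonated with LiN(SiMe3)2 at −78 °C and silylated with tert-butyldimethylsilyl triflate, which rejoins the route at 25. This variant relies on H6 being shielded by the angular methyl group and is therefore held in reserve.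

Step 16. The likely failure is poor facial selectivity, because the conformation of the ten-membered enone may override catalyst control; 1,4-reduction could also compete. The fallback uses substrate control and corrects the configuration afterwards. It sets out from 27. Luche reduction (NaBH4, CeCl3·7H2O, MeOH, −78 °C) should give the alcohol from peripheral attack. Any 28 is acetylated as in step 17. The (2S)-epimer F8 is converted by Mitsunobu inversion with 22 (PPh3, diisopropyl azodicarboxylate, toluene, 0 °C) directly into the acetate, which rejoins the route at 30.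

Step 3. The likely failure is ionisation or SN2′ substitution during the Mitsunobu step at the hindered allylic carbinol. That would erode the stereospecific hydrogen delivery (cis-fused product) or lead to elimination. The fallback uses palladium-catalysed formate hydrogenolysis. It sets out from 3, which is formylated (formic acetic anhydride, pyridine) to the 3β-formate F9. Pd(OAc)2 with PBu3 (zerovalent palladium formed in situ, dioxane, reflux) ionises the formate anti, decarboxylates it to a palladium hydride, and delivers the hydride from the metal to the more substituted terminus C5 on the α-face. This rejoins the route at 6.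

Further compounds

F1 | step 14 | (6R,8S)-13-acetoxy-2-(tert-butyldimethylsilyloxy)-8-hydroxygermacra-1(10),2,4,7(11)-tetraen-6,12-olide | O[C@H]1C/C(C)=C/C(O[Si](C)(C)C(C)(C)C)=C\C(C)=C\[C@H]2OC(=O)C(COC(C)=O)=C12
F2 | step 14 | (6R,8S)-13-acetoxy-8-hydroxy-2-oxogermacra-1(10)E,4E,7(11)-trien-6,12-olide | O[C@H]1C/C(C)=C/C(=O)C/C(C)=C/[C@H]2OC(=O)C(COC(C)=O)=C12
F3 | step 8 | 7α-hydroperoxy-2-oxo-5αH-eudesma-3,11(13)-dien-6α,12-olide | C=C1[C@]2(OO)CC[C@@]3(C)CC(=O)C=C(C)[C@@H]3[C@H]2OC1=O
F4 | step 8 | 7α-hydroxy-2-oxo-5αH-eudesma-3,11(13)-dien-6α,12-olide | C=C1[C@]2(O)CC[C@@]3(C)CC(=O)C=C(C)[C@@H]3[C@H]2OC1=O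
F5 | step 8 | triethylammonium salt of the 7α-O-[N-(methoxycarbonyl)sulfamoyl] derivative of F4 | C=C1[C@]2(OS(=O)(=O)[N-]C(=O)OC)CC[C@@]3(C)CC(=O)C=C(C)[C@@H]3[C@H]2OC1=O.CC[NH+](CC)CC
F6 | step 11 | 13-acetoxy-8α-hydroxy-2-oxo-5αH-eudesma-3,7(11)-dien-6α,12-olide | O[C@H]1C[C@@]3(C)CC(=O)C=C(C)[C@@H]3[C@H]2OC(=O)C(COC(C)=O)=C12
F7 | step 11 | 13-acetoxy-8α-(methacryloyloxy)-2-oxo-5αH-eudesma-3,7(11)-dien-6α,12-olide | C=C(C)C(=O)O[C@H]1C[C@@]3(C)CC(=O)C=C(C)[C@@H]3[C@H]2OC(=O)C(COC(C)=O)=C12
F8 | step 16 | (2S,6R,8S)-13-acetoxy-2-hydroxy-8-(methacryloyloxy)germacra-1(10)E,4E,7(11)-trien-6,12-olide | C=C(C)C(=O)O[C@H]1C/C(C)=C/[C@@H](O)C/C(C)=C/[C@H]2OC(=O)C(COC(C)=O)=C12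
F9 | step 3 | (11S)-3β-formyloxyeudesm-4-en-6α,12-olide | C[C@H]1[C@@H]2CC[C@]3(CC[C@H](OC=O)C(=C3[C@H]2OC1=O)C)C
A1 | alternative 1 | open-chain (E)-alkenyl iodide (C5) with C6 aldehyde cis to the C12 methyl ester, 2-O-acetyl, 13-O-acetyl, 8-O-triethylsilyl | I/C=C(C)/C[C@@H](OC(C)=O)/C=C(C)/C[C@H](O[Si](CC)(CC)CC)/C(C=O)=C(\COC(C)=O)C(=O)OC
A2 | alternative 1 | 8-O-triethylsilyl bicyclic core with both acetates | CC[Si](CC)(CC)O[C@H]1C/C(C)=C/[C@H](OC(C)=O)C/C(C)=C/[C@H]2OC(=O)C(COC(C)=O)=C12
A3 | alternative 2 | open-chain C1–C10 alkyne with C8–C9 terminal epoxide, 2-O-tert-butyldimethylsilyl, 6-O-(4-methoxybenzyl), 7-O-triethylsilyl | CC#C[C@H](O[Si](C)(C)C(C)(C)C)C/C(C)=C/[C@@H](OCc1ccc(OC)cc1)[C@H](O[Si](CC)(CC)CC)[C@@H]2CO2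
A4 | alternative 2 | ten-membered 8-hydroxy-1(10),4-diene with differentiated C6 and C7 oxygens | O[C@H]1C/C(C)=C/[C@H](O[Si](C)(C)C(C)(C)C)C/C(C)=C/[C@@H](OCc2ccc(OC)cc2)[C@@H]1O[Si](CC)(CC)CC
A5 | alternative 3 | C7-iodobutenolide with the C8 aldehyde side chain, 2,13-di-O-acetyl | O=CC/C(C)=C/[C@H](OC(C)=O)C/C(C)=C/[C@H]1OC(=O)C(COC(C)=O)=C1I
A6 | alternative 3 | 8-hydroxy macrocycle lacking only the methacryloyl group | O[C@H]1C/C(C)=C/[C@H](OC(C)=O)C/C(C)=C/[C@H]2OC(=O)C(COC(C)=O)=C12
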